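**Retrosynthetic overview**
1. Target 25 ← protected precursor 24 by one acidolysis that removes two catechol acetonides and one tert-butyl ester.
2. 24 ← Heck coupling of aryl bromide 16 with the acrylate 23 of the (R)-aryl-lactate; this forms the E-cinnamate.
3. 16 ← aldol addition of the enolate of 7-bromo-1,4-benzodioxin-2(3H)-one 12 to aldehyde 5, then dehydration; this is the key C–C bond and gives the Z-benzylidene.
4. 23 ← Cu-catalysed opening of methyl (R)-glycidate 17 by aryl Grignard reagent 18; the stereocentre comes from the chiral pool.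
5. Ring order: the benzodioxole (acetonide) ring first (step 1), then the 1,4-dioxin-2-one ring by etherification, Dakin oxidation and lactonisation (steps 4–6) before the aldol; no ring is closed afterwards.

Assumption: read from the SMILES, the lactate carbon is (R), the cinnamate is E and the benzylidene is Z (aryl cis to the ring ether oxygen).

**Route**

Step 1
Reactants: 1 catechol
Product: 2 2,2-dimethyl-1,3-benzodioxole
Conditions: 2,2-dimethoxypropane, TsOH (cat.), toluene, reflux, 4 Å MS (Soxhlet)
Reagents that add atoms: 2,2-dimethoxypropane, COC(C)(C)OC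
Why: Acid-catalysed transketalisation (acetonide formation) is driven to completion by trapping methanol.

Step 2
Reactants: 2 2,2-dimethyl-1,3-benzodioxole
Product: 3 5-bromo-2,2-dimethyl-1,3-benzodioxole
Conditions: NBS, DMF, 0 °C → rt
Reagents that add atoms: N-bromosuccinimide, O=C1CCC(=O)N1Br
Why: Electrophilic aromatic bromination of the symmetrical dialkoxyarene goes para to a ring oxygen, giving the 5-bromide.

Step 3
Reactants: 3 5-bromo-2,2-dimethyl-1,3-benzodioxole
Product: 5 2,2-dimethyl-1,3-benzodioxole-5-carbaldehyde, via aryllithium 4 (not isolated)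
Conditions: n-BuLi, THF, −78 °C; DMF, −78 → 0 °C; aq NH4Cl
Reagents that add atoms: N,N-dimethylformamide, CN(C)C=O
Why: Bromine–lithium exchange followed by formylation of the aryllithium with DMF gives the aldehyde, and the base-stable acetonide survives the mild NH4Cl work-up.

Step 4
Reactants: 6 5-bromo-2-hydroxybenzaldehyde; 7 tert-butyl bromoacetate
Product: 8 tert-butyl 2-(4-bromo-2-formylphenoxy)acetate
Conditions: K2CO3, DMF, rt
Reagents that add atoms: none
Why: Williamson ether synthesis on the phenoxide places the ether oxygen para to bromine, and room temperature avoids aldol cyclisation to a benzofuran.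

Step 5
Reactants: 8 tert-butyl 2-(4-bromo-2-formylphenoxy)acetate
Product: 10 tert-butyl 2-(4-bromo-2-hydroxyphenoxy)acetate, via aryl formate 9 (not isolated)
Conditions: mCPBA, CH2Cl2, rt; then MeOH, Et3N (cat.), 0 °C
Reagents that add atoms: meta-chloroperoxybenzoic acid, OOC(=O)c1cccc(Cl)c1
Why: Baeyer–Villiger (Dakin-type) oxidation of the ortho-alkoxybenzaldehyde proceeds with aryl migration, and the labile aryl formate is methanolysed to the phenol.

Step 6
Reactants: 10 tert-butyl 2-(4-bromo-2-hydroxyphenoxy)acetate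
Product: 12 7-bromo-1,4-benzodioxin-2(3H)-one, via hydroxy acid 11 (not isolated)
Conditions: TsOH·H2O (10 mol%), toluene, reflux, Dean–Stark
Reagents that add atoms: none
Why: Acid cleaves the tert-butyl ester with loss of isobutene, and the ortho-hydroxy acid closes by Fischer lactonisation to the six-membered aryl lactone.

Step 7
Reactants: 12 7-bromo-1,4-benzodioxin-2(3H)-one; 5 2,2-dimethyl-1,3-benzodioxole-5-carbaldehyde
Product: 14 7-bromo-3-[(2,2-dimethyl-1,3-benzodioxol-5-yl)(hydroxy)methyl]-1,4-benzodioxin-2(3H)-one (racemic diastereomer mixture), via lithium enolate 13 (not isolated)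
Conditions: LiN(SiMe3)2, THF, −78 °C (12 added to the base); then 5, −78 °C; AcOH quench at −78 °C
Reagents that add atoms: none
Why: Directed crossed aldol addition of the pre-formed lactone enolate to a non-enolisable aldehyde; inverse addition and a cold quench suppress Claisen self-condensation and β-lactone formation, and the two new stereocentres are erased in step 8.

Step 8
Reactants: 14 7-bromo-3-[(2,2-dimethyl-1,3-benzodioxol-5-yl)(hydroxy)methyl]-1,4-benzodioxin-2(3H)-one
Product: 16 (3Z)-7-bromo-3-[(2,2-dimethyl-1,3-benzodioxol-5-yl)methylidene]-1,4-benzodioxin-2(3H)-one, via mesylate 15 (not isolated)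
Conditions: MsCl, Et3N, CH2Cl2, 0 °C; then DBU, 0 °C → rt
Reagents that add atoms: none
Why: Mesylation and E1cB elimination complete the aldol condensation, and the reversible enolate pathway should deliver the thermodynamically preferred Z isomer (aryl anti to the lactone carbonyl, as in aurones and azlactones).

Step 9
Reactants: 3 5-bromo-2,2-dimethyl-1,3-benzodioxole; 17 methyl (2R)-oxirane-2-carboxylate (methyl (R)-glycidate)
Product: 19 methyl (2R)-3-(2,2-dimethyl-1,3-benzodioxol-5-yl)-2-hydroxypropanoate, via aryl Grignard reagent 18 (not isolated)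
Conditions: Mg, I2 (cat.), THF, reflux; CuI (15 mol%), 17, THF, −40 → −20 °C; aq NH4Cl
Reagents that add atoms: none
Why: Copper-catalysed SN2 opening of the glycidate at the terminal CH2 leaves the chiral-pool stereocentre untouched, so the (R) descriptor carries through.

Step 10
Reactants: 19 methyl (2R)-3-(2,2-dimethyl-1,3-benzodioxol-5-yl)-2-hydroxypropanoate
Product: 20 (2R)-3-(2,2-dimethyl-1,3-benzodioxol-5-yl)-2-hydroxypropanoic acid
Conditions: LiOH·H2O, THF/H2O, 0 °C; then cold 1 M HCl to pH 3
Reagents that add atoms: lithium hydroxide, [Li+].[OH-]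
Why: Mild saponification at 0 °C hydrolyses the methyl ester without epimerising the α-hydroxy centre, and the catechol acetonide is stable to base and brief cold dilute acid.

Step 11
Reactants: 20 (2R)-3-(2,2-dimethyl-1,3-benzodioxol-5-yl)-2-hydroxypropanoic acid
Product: 21 tert-butyl (2R)-3-(2,2-dimethyl-1,3-benzodioxol-5-yl)-2-hydroxypropanoate
Conditions: Cl3CC(=NH)O-t-Bu, CH2Cl2/cyclohexane, rt
Reagents that add atoms: tert-butyl 2,2,2-trichloroacetimidate, CC(C)(C)OC(=N)C(Cl)(Cl)Cl
Why: Imidate tert-butylation without added Lewis acid is selective for the carboxylic acid over the secondary alcohol, giving an ester that later falls off under the same acid as the acetonides.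

Step 12
Reactants: 21 tert-butyl (2R)-3-(2,2-dimethyl-1,3-benzodioxol-5-yl)-2-hydroxypropanoate; 22 acryloyl chloride
Product: 23 tert-butyl (2R)-2-(acryloyloxy)-3-(2,2-dimethyl-1,3-benzodioxol-5-yl)propanoate
Conditions: i-Pr2NEt, CH2Cl2, −20 → 0 °C
Reagents that add atoms: none
Why: O-acylation of the secondary alcohol with the acid chloride breaks no bond at the stereocentre, so the (R) configuration is retained.

Step 13
Reactants: 16 (3Z)-7-bromo-3-[(2,2-dimethyl-1,3-benzodioxol-5-yl)methylidene]-1,4-benzodioxin-2(3H)-one; 23 tert-butyl (2R)-2-(acryloyloxy)-3-(2,2-dimethyl-1,3-benzodioxol-5-yl)propanoate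
Product: 24 tert-butyl (2R)-2-{[(2E)-3-{(3Z)-3-[(2,2-dimethyl-1,3-benzodioxol-5-yl)methylidene]-2-oxo-2,3-dihydro-1,4-benzodioxin-7-yl}prop-2-enoyl]oxy}-3-(2,2-dimethyl-1,3-benzodioxol-5-yl)propanoate
Conditions: Pd[P(t-Bu)3]2 (5 mol%, zerovalent palladium), Cy2NMe, 1,4-dioxane, 60 °C
Reagents that add atoms: none
Why: Mizoroki–Heck coupling of the unhindered aryl bromide with the acrylate gives the E-cinnamate by syn insertion and syn β-hydride elimination, under a mild non-nucleophilic amine base that spares the aryl lactone and the stereocentre.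

Step 14
Reactants: 24 fully protected precursor
Product: 25 (2R)-2-{[(2E)-3-{(3Z)-3-[(3,4-dihydroxyphenyl)methylidene]-2-oxo-2,3-dihydro-1,4-benzodioxin-7-yl}prop-2-enoyl]oxy}-3-(3,4-dihydroxyphenyl)propanoic acid (target)
Conditions: TFA/H2O (9:1), 0 °C → rt; reverse-phase HPLC
Reagents that add atoms: none
Why: Global acidolysis hydrolyses both catechol acetonides (to acetone) and cleaves the tert-butyl ester (to isobutene), while the aryl lactone, both alkenes and the stereocentre are stable to non-nucleophilic acid.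

**Compound list**
1 | catechol | Oc1ccccc1O | starting material
2 | 2,2-dimethyl-1,3-benzodioxole | CC1(C)Oc2ccccc2O1 | intermediate
3 | 5-bromo-2,2-dimethyl-1,3-benzodioxole | CC1(C)Oc2ccc(Br)cc2O1 | intermediate
4 | (2,2-dimethyl-1,3-benzodioxol-5-yl)lithium | [Li]c1ccc2OC(C)(C)Oc2c1 | intermediate (not isolated)
5 | 2,2-dimethyl-1,3-benzodioxole-5-carbaldehyde | CC1(C)Oc2ccc(C=O)cc2O1 | intermediate
6 | 5-bromo-2-hydroxybenzaldehyde | O=Cc1cc(Br)ccc1O | starting material
7 | tert-butyl bromoacetate | CC(C)(C)OC(=O)CBr | starting material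
8 | tert-butyl 2-(4-bromo-2-formylphenoxy)acetate | CC(C)(C)OC(=O)COc1ccc(Br)cc1C=O | intermediate
9 | tert-butyl 2-[4-bromo-2-(formyloxy)phenoxy]acetate | CC(C)(C)OC(=O)COc1ccc(Br)cc1OC=O | intermediate (not isolated)
10 | tert-butyl 2-(4-bromo-2-hydroxyphenoxy)acetate | CC(C)(C)OC(=O)COc1ccc(Br)cc1O | intermediate
11 | 2-(4-bromo-2-hydroxyphenoxy)acetic acid | OC(=O)COc1ccc(Br)cc1O | intermediate (not isolated)
12 | 7-bromo-1,4-benzodioxin-2(3H)-one | O=C1COc2ccc(Br)cc2O1 | intermediate
13 | lithium enolate of 12 (lithium 7-bromo-1,4-benzodioxin-2-olate) | [Li]OC1=COc2ccc(Br)cc2O1 | intermediate (not isolated)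
14 | 7-bromo-3-[(2,2-dimethyl-1,3-benzodioxol-5-yl)(hydroxy)methyl]-1,4-benzodioxin-2(3H)-one, racemic diastereomer mixture | OC(c1ccc2OC(C)(C)Oc2c1)C1Oc2ccc(Br)cc2OC1=O | intermediate
15 | (7-bromo-2-oxo-2,3-dihydro-1,4-benzodioxin-3-yl)(2,2-dimethyl-1,3-benzodioxol-5-yl)methyl methanesulfonate | CS(=O)(=O)OC(c1ccc2OC(C)(C)Oc2c1)C1Oc2ccc(Br)cc2OC1=O | intermediate (not isolated)
16 | (3Z)-7-bromo-3-[(2,2-dimethyl-1,3-benzodioxol-5-yl)methylidene]-1,4-benzodioxin-2(3H)-one | Brc1ccc2c(c1)OC(=O)/C(=C/c1ccc3OC(C)(C)Oc3c1)O2 | intermediate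
17 | methyl (2R)-oxirane-2-carboxylate | COC(=O)[C@H]1CO1 | starting material
18 | (2,2-dimethyl-1,3-benzodioxol-5-yl)magnesium bromide | CC1(C)Oc2ccc([Mg]Br)cc2O1 | intermediate (not isolated)
19 | methyl (2R)-3-(2,2-dimethyl-1,3-benzodioxol-5-yl)-2-hydroxypropanoate | COC(=O)[C@H](O)Cc1ccc2OC(C)(C)Oc2c1 | intermediate
20 | (2R)-3-(2,2-dimethyl-1,3-benzodioxol-5-yl)-2-hydroxypropanoic acid | OC(=O)[C@H](O)Cc1ccc2OC(C)(C)Oc2c1 | intermediate
21 | tert-butyl (2R)-3-(2,2-dimethyl-1,3-benzodioxol-5-yl)-2-hydroxypropanoate | CC(C)(C)OC(=O)[C@H](O)Cc1ccc2OC(C)(C)Oc2c1 | intermediate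
22 | acryloyl chloride | C=CC(=O)Cl | starting material
23 | tert-butyl (2R)-2-(acryloyloxy)-3-(2,2-dimethyl-1,3-benzodioxol-5-yl)propanoate | CC(C)(C)OC(=O)[C@H](OC(=O)C=C)Cc1ccc2OC(C)(C)Oc2c1 | intermediate
24 | tert-butyl (2R)-2-{[(2E)-3-{(3Z)-3-[(2,2-dimethyl-1,3-benzodioxol-5-yl)methylidene]-2-oxo-2,3-dihydro-1,4-benzodioxin-7-yl}prop-2-enoyl]oxy}-3-(2,2-dimethyl-1,3-benzodioxol-5-yl)propanoate | CC(C)(C)OC(=O)[C@H](OC(=O)/C=C/c1ccc2c(c1)OC(=O)/C(=C/c1ccc3OC(C)(C)Oc3c1)O2)Cc1ccc2OC(C)(C)Oc2c1 | intermediate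
25 | (2R)-2-{[(2E)-3-{(3Z)-3-[(3,4-dihydroxyphenyl)methylidene]-2-oxo-2,3-dihydro-1,4-benzodioxin-7-yl}prop-2-enoyl]oxy}-3-(3,4-dihydroxyphenyl)propanoic acid | O=C(/C=C/c1ccc2c(c1)OC(=O)/C(=C/c1ccc(O)c(O)c1)O2)O[C@H](Cc1ccc(O)c(O)c1)C(=O)O | target

**Step count**
Total steps: 14. Longest linear sequence: 8 steps (1 → 2 → 3 → 19 → 20 → 21 → 23 → 24 → 25).

**Three steps most likely to fail, with fallbacks**

The first risk is step 7, the aldol of the aryl-lactone enolate. The lithium enolate of an aryl ester can acylate unreacted lactone, and the aldolate can expel the phenoxide on warming. The fallback avoids a metal enolate altogether. It sets out from 12, which is soft-enolised (TBSOTf, Et3N, CH2Cl2, 0 °C) to the silyl ketene acetal [(7-bromo-1,4-benzodioxin-2-yl)oxy](tert-butyl)dimethylsilane F1. A Mukaiyama aldol addition of this acetal to aldehyde 5 (BF3·OEt2, CH2Cl2, −78 °C, aqueous work-up) gives the aldol adduct directly, so the fallback comes back to the route at 14.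

The second risk is step 9, the copper-catalysed opening of the glycidic ester. The Grignard reagent may attack the ester, or magnesium halide may open the epoxide to a halohydrin. The fallback uses an epoxide with no ester and adjusts the oxidation level afterwards. It sets out from 3 (through Grignard reagent 18), which opens (R)-benzyl glycidyl ether, C(OCc1ccccc1)[C@H]1CO1, under CuI catalysis (THF, −30 °C) to give (2R)-1-(benzyloxy)-3-(2,2-dimethyl-1,3-benzodioxol-5-yl)propan-2-ol F2. Hydrogenolysis (H2, Pd/C, EtOAc) gives (2R)-3-(2,2-dimethyl-1,3-benzodioxol-5-yl)propane-1,2-diol F3. Selective oxidation of the primary alcohol (TEMPO cat., NaOCl cat., NaClO2, MeCN/pH 6.7 phosphate buffer, 35 °C) gives the hydroxy acid, so the fallback comes back to the route at 20.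

The third risk is step 13, the Heck coupling on the sensitive benzylidene lactone. The coupling may be sluggish or the acrylate may oligomerise under basic Heck conditions. The fallback separates arylation from alkene construction. It sets out from 16, which undergoes base-free Stille vinylation (tributyl(vinyl)stannane, Pd(PPh3)4 as zerovalent palladium, toluene, 90 °C) to give (3Z)-3-[(2,2-dimethyl-1,3-benzodioxol-5-yl)methylidene]-7-ethenyl-1,4-benzodioxin-2(3H)-one F4. Olefin cross-metathesis of this styrene with acrylate 23 (second-generation Grubbs catalyst, CH2Cl2, 40 °C) gives the E-cinnamate, so the fallback comes back to the route at 24. The trisubstituted, electron-poor benzylidene alkene is inert to metathesis.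

**Further compounds**
F1 | step 7 | [(7-bromo-1,4-benzodioxin-2-yl)oxy](tert-butyl)dimethylsilane | CC(C)(C)[Si](C)(C)OC1=COc2ccc(Br)cc2O1
F2 | step 9 | (2R)-1-(benzyloxy)-3-(2,2-dimethyl-1,3-benzodioxol-5-yl)propan-2-ol | C(OCc1ccccc1)[C@H](O)Cc1ccc2OC(C)(C)Oc2c1
F3 | step 9 | (2R)-3-(2,2-dimethyl-1,3-benzodioxol-5-yl)propane-1,2-diol | OC[C@H](O)Cc1ccc2OC(C)(C)Oc2c1
F4 | step 13 | (3Z)-3-[(2,2-dimethyl-1,3-benzodioxol-5-yl)methylidene]-7-ethenyl-1,4-benzodioxin-2(3H)-one | C=Cc1ccc2c(c1)OC(=O)/C(=C/c1ccc3OC(C)(C)Oc3c1)O2
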